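**Plan**

- Feature used: the furanone oxygen lies between C3 and C10, and these two carbons are also joined through C1(=O)–C2. The 3(2H)-furanone (O, C3, C2, C1, C10) is therefore a cyclobutanone C1–C2–C3–C10 whose exocyclic oxygen on C3 has moved into the ring, and the ten-membered carbocycle is a cyclooctene plus these two carbons.
- Retrosynthesis: cut O–C10 and rejoin C3–C10 (a bicyclo[6.2.0] 3-silyloxycyclobutanone); cut C1–C10 and C2–C3 (dichloroketene + silyl dienol ether of a cyclooctenone); then cut C3–C4 (Nozaki–Hiyama–Kishi), C4=C5 (Stork–Zhao), the C8 ester, C7–C8 (dithiane conjugate addition to a butenolide) and C11=C13 (Mannich).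
- Forward: lactone first, then the eight-membered ring, then the four-membered ring; the last operation makes the furanone, the oxygen bridge and the ten-membered ring together.
- Stereochemistry: C6 from (S)-5-(hydroxymethyl)butenolide; C7 by anti conjugate addition; C8 by CBS reduction; C10 from the face of the ketene addition (anti to the C8 ester), passed on with overall retention by bromination and O-displacement; 4Z from the Z-iodoalkene and the ring.

Key step: step 19

Remark: locants C1–C15 are those of the target (C1 furanone C=O, C2 furanone CH, C3 furanone C–O, C4=C5 ring alkene, C6 lactone O–CH, C7, C8 ester carbon, C9 CH2, C10 quaternary C–O, C11–C13 methylene lactone, C14/C15 methyls). The CH(CH3) centre that becomes C10 is drawn with the configuration of the purchased bromide, but it is made trigonal in step 16, so its integrity is not needed.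

**Step 1**
Reactants: 1 (S)-3-bromo-2-methylpropan-1-ol
Product: 2 (S)-(3-bromo-2-methylpropoxy)(tert-butyl)diphenylsilane
Conditions: TBDPSCl, imidazole, DMF, 0 °C → rt
Reagents that add atoms: tert-butyl(chloro)diphenylsilane, CC(C)(C)[Si](Cl)(c1ccccc1)c1ccccc1
Why: Imidazole-promoted silylation of the primary alcohol, which does not involve the stereocentre.

**Step 2**
Reactants: 3 1,3-dithiane; 2 (S)-(3-bromo-2-methylpropoxy)(tert-butyl)diphenylsilane
Product: 5 (R)-2-[3-(tert-butyldiphenylsilyloxy)-2-methylpropyl]-1,3-dithiane, via 2-lithio-1,3-dithiane 4 (not isolated)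
Conditions: n-BuLi, THF, −30 °C; then 2, −30 °C → rt
Reagents that add atoms: none
Why: Corey–Seebach alkylation, in which the lithiodithiane displaces the primary bromide (SN2) and one acidic dithiane C–H remains for step 4.

**Step 3**
Reactants: 6 (S)-5-(hydroxymethyl)furan-2(5H)-one
Product: 7 (S)-5-[(tert-butyldimethylsilyloxy)methyl]furan-2(5H)-one
Conditions: TBSCl, imidazole, CH2Cl2, 0 °C → rt
Reagents that add atoms: tert-butyl(chloro)dimethylsilane, CC(C)(C)[Si](C)(C)Cl
Why: Standard O-silylation; the γ-stereocentre (later C6) comes from the commercial (S)-butenolide.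

**Step 4**
Reactants: 5 (R)-2-[3-(tert-butyldiphenylsilyloxy)-2-methylpropyl]-1,3-dithiane; 7 (S)-5-[(tert-butyldimethylsilyloxy)methyl]furan-2(5H)-one
Product: 10 all-trans Mannich lactone (3-dimethylaminomethyl-4-dithianyl-5-silyloxymethyl-γ-butyrolactone), via 2-lithio-2-alkyl-1,3-dithiane 8 (not isolated), via lithium lactone enolate 9 (not isolated)
Conditions: n-BuLi, THF, −20 °C; HMPA, −78 °C; 7; then Me2N+=CH2 I−, −78 °C → rt
Reagents that add atoms: N,N-dimethylmethyleneiminium iodide (Eschenmoser's salt), C=[N+](C)C.[I-]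
Why: In THF/HMPA the 2-alkyl-2-lithiodithiane adds 1,4 to the butenolide anti to the CH2OTBS group (C7 trans to C6, as for related sulfur-stabilised anions on 5-silyloxymethylbutenolides), and the lactone enolate is intercepted in a Mannich reaction anti to the new substituent.

**Step 5**
Reactants: 10 all-trans Mannich lactone
Product: 12 dithianyl α-methylene-γ-butyrolactone, via quaternary ammonium iodide 11 (not isolated)
Conditions: MeI, MeOH, rt; then aq. NaHCO3, CH2Cl2, rt
Reagents that add atoms: none
Why: Exhaustive methylation and mild-base β-elimination (Eschenmoser α-methylenation) unveil the methylene lactone while the sp3 dithiane carbon still blocks enolisation next to C7.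

**Step 6**
Reactants: 12 dithianyl α-methylene-γ-butyrolactone
Product: 13 β-acyl α-methylene lactone (C8 ketone)
Conditions: PhI(OCOCF3)2, MeCN/H2O (9:1), 0 °C, 15 min; pH 7 work-up
Reagents that add atoms: water, O
Why: Oxidative dithioacetal hydrolysis with the iodine(III) reagent is fast, acidic and base-free, which should avoid exo-to-endo migration of the methylene group and β-elimination of the lactone oxygen.

**Step 7**
Reactants: 13 β-acyl α-methylene lactone (C8 ketone)
Product: 14 (8R)-alcohol
Conditions: (S)-2-methyl-CBS-oxazaborolidine, catecholborane, toluene, −78 °C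
Reagents that add atoms: none
Why: Corey–Bakshi–Shibata reduction in which, with the branched C7 side as the large group, the (S)-catalyst should give the (8R)-carbinol by reagent control; catecholborane at −78 °C leaves the methylene lactone alone.

**Step 8**
Reactants: 14 (8R)-alcohol
Product: 15 C8 isovalerate
Conditions: isovaleric anhydride, DMAP (cat.), pyridine, CH2Cl2, 0 °C → rt
Reagents that add atoms: 3-methylbutanoic anhydride, CC(C)CC(=O)OC(=O)CC(C)C
Why: DMAP-catalysed acylation of the secondary alcohol installs the ester of the target with retention at C8.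

**Step 9**
Reactants: 15 C8 isovalerate
Product: 16 primary alcohol at C5
Conditions: PPTS (cat.), MeOH, rt
Reagents that add atoms: none
Why: Acid-catalysed methanolysis removes the primary TBS ether much faster than the TBDPS ether and does not touch the esters.

**Step 10**
Reactants: 16 primary alcohol at C5
Product: 17 C5 aldehyde
Conditions: Dess–Martin periodinane, NaHCO3, CH2Cl2, 0 °C → rt
Reagents that add atoms: none
Why: Dess–Martin oxidation gives the α-acyloxy aldehyde under near-neutral conditions, so C6 should not epimerise.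

**Step 11**
Reactants: 17 C5 aldehyde
Product: 18 (Z)-2-iodoalkene
Conditions: Ph3P+Et I−, n-BuLi, THF; I2, −78 °C; NaHMDS, −20 °C; then 17, −78 °C
Reagents that add atoms: ethyltriphenylphosphonium iodide, CC[P+](c1ccccc1)(c1ccccc1)c1ccccc1.[I-]; iodine, II
Why: Stork–Zhao olefination with the α-iodo ylide gives the Z-iodoalkene (iodine cis to C6), which fixes the later 4Z ring alkene; at −78 °C the aldehyde should react faster than the methylene lactone.

**Step 12**
Reactants: 18 (Z)-2-iodoalkene
Product: 19 primary alcohol at C3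
Conditions: HF·pyridine, pyridine/THF, 0 °C → rt
Reagents that add atoms: none
Why: Buffered fluoride cleaves the TBDPS ether without acyl migration or attack on the vinyl iodide.

**Step 13**
Reactants: 19 primary alcohol at C3
Product: 20 C3 aldehyde
Conditions: Dess–Martin periodinane, NaHCO3, CH2Cl2, 0 °C → rt
Reagents that add atoms: none
Why: Dess–Martin oxidation to the aldehyde; epimerisation of its α-methyl centre is of no consequence.

**Step 14**
Reactants: 20 C3 aldehyde
Product: 21 cyclooctenol (carbinol epimers)
Conditions: CrCl2 (excess), NiCl2 (cat.), DMSO, rt, 0.005 M, slow addition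
Reagents that add atoms: none
Why: Intramolecular Nozaki–Hiyama–Kishi reaction, in which the alkenylchromium adds only to the aldehyde with retention of the Z geometry and closes the eight-membered ring at C3–C4 under high dilution.

**Step 15**
Reactants: 21 cyclooctenol (carbinol epimers)
Product: 22 cyclooctenone
Conditions: Dess–Martin periodinane, CH2Cl2, rt
Reagents that add atoms: none
Why: Dess–Martin oxidation of both allylic alcohol epimers converges on the enone.

**Step 16**
Reactants: 22 cyclooctenone
Product: 23 triethylsilyl dienol ether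
Conditions: Et3SiOTf, Et3N, CH2Cl2, −78 → 0 °C
Reagents that add atoms: triethylsilyl trifluoromethanesulfonate, CC[Si](CC)(CC)OS(=O)(=O)C(F)(F)F
Why: Soft enolisation takes the only α'-hydrogen (C10–H) and gives the cross-conjugated 2-silyloxydiene; the esters are not enolised and the lactone has no α-hydrogen.

**Step 17**
Reactants: 23 triethylsilyl dienol ether
Product: 24 dichlorocyclobutanone (bicyclo[6.2.0] core)
Conditions: Cl2CHCOCl, Et3N (slow addition), Et2O/hexane, 0 °C → rt
Reagents that add atoms: dichloroacetyl chloride, O=C(Cl)C(Cl)Cl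
Why: [2+2] cycloaddition of dichloroketene made in situ with the silyl enol ether, in which the carbonyl carbon bonds to the nucleophilic C10 and CCl2 to the oxygenated C3, the ring fusion must be cis, and the ketene should approach anti to the pseudo-axial C8 ester held by the trans-fused lactone, which sets the C3/C10 fusion.

**Step 18**
Reactants: 24 dichlorocyclobutanone (bicyclo[6.2.0] core)
Product: 25 3-silyloxycyclobutanone
Conditions: Zn dust, AcOH, THF, 0 °C → rt
Reagents that add atoms: none
Why: Zinc reduces the two α-C–Cl bonds (standard after dichloroketene additions) and should neither open the silyloxycyclobutanone nor reduce the methylene lactone.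

**Step 19**
Reactants: 25 3-silyloxycyclobutanone
Product: 28 target CNP0409052.1, via ten-membered enol silane 26 (not isolated), via α'-bromo-1,3-diketone 27 (not isolated)
Conditions: Et3SiOTf (10 mol%), 2,6-di-tert-butyl-4-methylpyridine (20 mol%), CH2Cl2, −78 °C; NBS (1.0 equiv), −78 °C; Et3N, −78 → 0 °C
Reagents that add atoms: none
Why: Proposed new method: catalytic Et3SiOTf silylates the strained ketone of the donor–acceptor cyclobutane 25, and the ring-fusion bond C3–C10 heterolyses with push from the C3 silyloxy group (retro-Mukaiyama aldol with silyl transfer), which releases the four-ring strain and turns the bicyclo[6.2.0] frame into the ten-membered 3-oxo enol silane 26; NBS then brominates C10 and triethylamine lets the C3 enolate oxygen displace the tertiary α-keto bromide, so the oxygen that was exocyclic on C3 ends up between C3 and C10 and the cyclobutanone has grown into the 3(2H)-furanone. The closest known reactions are the acid ring expansion of 1-silyloxybicyclo[n.2.0]alkan-(n+3)-ones to cycloalkane-1,3-diones, the Lewis-acid opening of 3-alkoxycyclobutanones, the α-bromination of silyl enol ethers and the base cyclisation of α'-bromo-1,3-diketones to 3(2H)-furanones. The furanone closes 5-exo-tet through oxygen, and the same closure lays the oxygen bridge across the ten-membered ring. C10 is the only new stereocentre: bromine should enter the outer face of 26, whose inner face is covered by the ring loop that carried C3, and the oxygen then displaces it from inside with inversion, so the configuration fixed at the ring fusion in step 17 is transferred with overall retention (10S). The step needs cleavage of the ring-fusion bond and not of C2–C3 (secured by the more substituted enol silane and the allyl-stabilised oxocarbenium at C3), bromination before the enol silane can flip or scramble (secured at −78 °C), and O- over C-alkylation (C-attack would need a cyclopropanone).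

**Compound list**

1 | (S)-3-bromo-2-methylpropan-1-ol | OC[C@H](C)CBr | starting material
2 | (S)-(3-bromo-2-methylpropoxy)(tert-butyl)diphenylsilane | BrC[C@@H](C)CO[Si](c1ccccc1)(c1ccccc1)C(C)(C)C | intermediate
3 | 1,3-dithiane | C1CSCSC1 | starting material
4 | 2-lithio-1,3-dithiane | [Li]C1SCCCS1 | intermediate (not isolated)
5 | (R)-2-[3-(tert-butyldiphenylsilyloxy)-2-methylpropyl]-1,3-dithiane | C1CSC(SC1)C[C@@H](C)CO[Si](c1ccccc1)(c1ccccc1)C(C)(C)C | intermediate
6 | (S)-5-(hydroxymethyl)furan-2(5H)-one | O=C1C=C[C@@H](CO)O1 | starting material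
7 | (S)-5-[(tert-butyldimethylsilyloxy)methyl]furan-2(5H)-one | O=C1C=C[C@@H](CO[Si](C)(C)C(C)(C)C)O1 | intermediate
8 | 2-lithio derivative of 5 | [Li]C1(SCCCS1)C[C@@H](C)CO[Si](c1ccccc1)(c1ccccc1)C(C)(C)C | intermediate (not isolated)
9 | lithium enolate of the conjugate adduct (dithianyl group on C7 trans to CH2OTBS on C6) | [Li]OC1=C[C@H](C2(SCCCS2)C[C@@H](C)CO[Si](c3ccccc3)(c4ccccc4)C(C)(C)C)[C@@H](CO[Si](C)(C)C(C)(C)C)O1 | intermediate (not isolated)
10 | Mannich lactone: γ-butyrolactone with CH2NMe2 on C11, the 2-alkyl-1,3-dithian-2-yl group on C7 and CH2OTBS on C6, all trans | CN(C)C[C@@H]1C(=O)O[C@H](CO[Si](C)(C)C(C)(C)C)[C@H]1C2(SCCCS2)C[C@@H](C)CO[Si](c3ccccc3)(c4ccccc4)C(C)(C)C | intermediate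
11 | trimethylammonium iodide of 10 | C[N+](C)(C)C[C@@H]1C(=O)O[C@H](CO[Si](C)(C)C(C)(C)C)[C@H]1C2(SCCCS2)C[C@@H](C)CO[Si](c3ccccc3)(c4ccccc4)C(C)(C)C.[I-] | intermediate (not isolated)
12 | α-methylene-γ-butyrolactone with the dithiane at C8 (C6/C7 trans) | C=C1C(=O)O[C@H](CO[Si](C)(C)C(C)(C)C)[C@H]1C2(SCCCS2)C[C@@H](C)CO[Si](c3ccccc3)(c4ccccc4)C(C)(C)C | intermediate
13 | C8 ketone: 4-acyl-3-methylene lactone (C6/C7 trans) | C=C1C(=O)O[C@H](CO[Si](C)(C)C(C)(C)C)[C@H]1C(=O)C[C@@H](C)CO[Si](c2ccccc2)(c3ccccc3)C(C)(C)C | intermediate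
14 | (8R)-alcohol | C=C1C(=O)O[C@H](CO[Si](C)(C)C(C)(C)C)[C@H]1[C@H](O)C[C@@H](C)CO[Si](c2ccccc2)(c3ccccc3)C(C)(C)C | intermediate
15 | C8 isovalerate (3-methylbutanoate) of 14 | C=C1C(=O)O[C@H](CO[Si](C)(C)C(C)(C)C)[C@H]1[C@H](OC(=O)CC(C)C)C[C@@H](C)CO[Si](c2ccccc2)(c3ccccc3)C(C)(C)C | intermediate
16 | primary alcohol at C5 (TBS removed) | C=C1C(=O)O[C@H](CO)[C@H]1[C@H](OC(=O)CC(C)C)C[C@@H](C)CO[Si](c2ccccc2)(c3ccccc3)C(C)(C)C | intermediate
17 | C5 aldehyde | C=C1C(=O)O[C@H](C=O)[C@H]1[C@H](OC(=O)CC(C)C)C[C@@H](C)CO[Si](c2ccccc2)(c3ccccc3)C(C)(C)C | intermediate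
18 | (Z)-2-iodoprop-1-enyl lactone (I cis to C6) | C=C1C(=O)O[C@H](/C=C(/C)I)[C@H]1[C@H](OC(=O)CC(C)C)C[C@@H](C)CO[Si](c2ccccc2)(c3ccccc3)C(C)(C)C | intermediate
19 | primary alcohol at C3 (TBDPS removed) | C=C1C(=O)O[C@H](/C=C(/C)I)[C@H]1[C@H](OC(=O)CC(C)C)C[C@@H](C)CO | intermediate
20 | C3 aldehyde | C=C1C(=O)O[C@H](/C=C(/C)I)[C@H]1[C@H](OC(=O)CC(C)C)C[C@@H](C)C=O | intermediate
21 | cyclooctenol: (Z)-cyclooctene with C3–OH (both epimers), trans-fused α-methylene lactone on C6/C7, C8 isovalerate | C=C1C(=O)O[C@@H]2/C=C(/C)C(O)[C@H](C)C[C@@H](OC(=O)CC(C)C)[C@@H]12 | intermediate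
22 | cyclooctenone: 6,8-dimethyl-3-methylene-2,7-dioxo-2,3,3a,4,5,6,7,9a-octahydrocycloocta[b]furan-4-yl 3-methylbutanoate (3a,9a-trans) | C=C1C(=O)O[C@@H]2/C=C(/C)C(=O)[C@H](C)C[C@@H](OC(=O)CC(C)C)[C@@H]12 | intermediate
23 | triethylsilyl dienol ether of 22 (C3(OSiEt3)=C10, conjugated to C4=C5) | C=C1C(=O)O[C@@H]2/C=C(/C)\C(O[Si](CC)(CC)CC)=C(C)/C[C@@H](OC(=O)CC(C)C)[C@@H]12 | intermediate
24 | dichlorocyclobutanone: cis-fused bicyclo[6.2.0] with C1=O, C2Cl2, C3–OSiEt3, C10–CH3; four-membered ring anti to the C8 ester | C=C1C(=O)O[C@@H]2/C=C(/C)[C@]3(O[Si](CC)(CC)CC)C(Cl)(Cl)C(=O)[C@]3(C)C[C@@H](OC(=O)CC(C)C)[C@@H]12 | intermediate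
25 | 3-triethylsilyloxycyclobutanone (dechlorinated 24) | C=C1C(=O)O[C@@H]2/C=C(/C)[C@]3(O[Si](CC)(CC)CC)CC(=O)[C@]3(C)C[C@@H](OC(=O)CC(C)C)[C@@H]12 | intermediate
26 | ten-membered enol silane: C1(OSiEt3)=C10(CH3) with C2 and C9 trans, C3 ketone | C=C1C(=O)O[C@@H]2/C=C(/C)C(=O)C/C(O[Si](CC)(CC)CC)=C(C)/C[C@@H](OC(=O)CC(C)C)[C@@H]12 | intermediate (not isolated)
27 | ten-membered α'-bromo-1,3-diketone (C10–Br, C1 and C3 ketones) | C=C1C(=O)O[C@@H]2/C=C(/C)C(=O)CC(=O)[C@](C)(Br)C[C@@H](OC(=O)CC(C)C)[C@@H]12 | intermediate (not isolated)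
28 | CNP0409052.1, (4Z,6R,7R,8R,10S)-furanoheliangolide 8-isovalerate | C=C1C(=O)O[C@@H]2/C=C(/C)C3=CC(=O)[C@](C)(C[C@@H](OC(=O)CC(C)C)[C@@H]12)O3 | target

**Step count and risks**

Total steps: 19. Longest linear sequence: 18 (steps 1, 2, 4–19).

Steps most likely to fail:

1. Step 19 (proposed new method). The kinetic enol silane may scramble to its conjugated isomers before it is brominated, or the tertiary bromide may lose HBr instead of being displaced. The fallback separates ring opening and oxidation with known reactions. It sets out from 25: heating in AcOH/H2O/i-PrOH (the hydrolytic two-carbon ring expansion used for cycloalkane-1,3-diones) should give the ten-membered 1,3-diketone F1. Me3SiOTf/Et3N converts this into the 1,3-bis(trimethylsilyloxy)diene F2, which dimethyldioxirane oxidises at its terminal carbon (Rubottom-type) to the α'-hydroxy-1,3-diketone F3. Acid (p-TsOH, CH2Cl2) then closes F3 by the classical cyclodehydration and the sequence comes back to the route at 28. In this variant the C10 configuration rests only on which face of the relaxed ring the oxidant meets, so C10 epimers may have to be separated.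

2. Step 17. The ketene may add with poor or reversed facial selectivity. The fallback sets out from 23 and uses the other adduct, the diastereomeric dichlorocyclobutanone F4 (four-membered ring syn to the C8 ester), which Zn/AcOH reduces to the cyclobutanone F5. The same Et3SiOTf fragmentation then gives the other planar form of 26, and instead of bromination and displacement (two inversions) a single outer-face oxygenation with dimethyldioxirane at −78 °C gives the α'-triethylsilyloxy-1,3-diketone F6 with the natural C10 configuration. Wet p-TsOH removes the silyl group and cyclodehydrates, and the sequence comes back to the route at 28. The two oxidation modes are stereocomplementary, so either ring-fusion diastereomer can be taken to the same C10 configuration.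

3. Step 14. Intermolecular coupling or reduction of the C–I bond may outrun the eight-membered ring closure. The fallback moves the ring-closing bond from C3–C4 to C4=C5 (metathesis). It sets out from 17: Takai–Lombardo methylenation (Zn, CH2Br2, TiCl4) gives the vinyl lactone F7, HF·pyridine the primary alcohol F8, and Dess–Martin oxidation the aldehyde F9. Intermolecular Nozaki–Hiyama–Kishi addition of 2-bromopropene gives the isopropenyl carbinol F10, and ring-closing metathesis (Grubbs second-generation catalyst, CH2Cl2, 40 °C, high dilution) comes back to the route at 21.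

**Further compounds**

F1 | step 19 | ten-membered 1,3-diketone (C1 and C3 ketones, C10–H epimers) | C=C1C(=O)O[C@@H]2/C=C(/C)C(=O)CC(=O)C(C)C[C@@H](OC(=O)CC(C)C)[C@@H]12
F2 | step 19 | 1,3-bis(trimethylsilyloxy)diene of F1 (C3(OSiMe3)=C2–C1(OSiMe3)=C10) | C=C1C(=O)O[C@@H]2/C=C(/C)C(O[Si](C)(C)C)=CC(O[Si](C)(C)C)=C(C)C[C@@H](OC(=O)CC(C)C)[C@@H]12
F3 | step 19 | ten-membered α'-hydroxy-1,3-diketone (C10–OH, natural C10 configuration) | C=C1C(=O)O[C@@H]2/C=C(/C)C(=O)CC(=O)[C@@](C)(O)C[C@@H](OC(=O)CC(C)C)[C@@H]12
F4 | step 17 | diastereomeric dichlorocyclobutanone (four-membered ring syn to the C8 ester) | C=C1C(=O)O[C@@H]2/C=C(/C)[C@@]3(O[Si](CC)(CC)CC)C(Cl)(Cl)C(=O)[C@@]3(C)C[C@@H](OC(=O)CC(C)C)[C@@H]12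
F5 | step 17 | diastereomeric 3-triethylsilyloxycyclobutanone | C=C1C(=O)O[C@@H]2/C=C(/C)[C@@]3(O[Si](CC)(CC)CC)CC(=O)[C@@]3(C)C[C@@H](OC(=O)CC(C)C)[C@@H]12
F6 | step 17 | ten-membered α'-triethylsilyloxy-1,3-diketone (natural C10 configuration) | C=C1C(=O)O[C@@H]2/C=C(/C)C(=O)CC(=O)[C@@](C)(O[Si](CC)(CC)CC)C[C@@H](OC(=O)CC(C)C)[C@@H]12
F7 | step 14 | vinyl lactone (C5=CH2) with TBDPS ether | C=C1C(=O)O[C@H](C=C)[C@H]1[C@H](OC(=O)CC(C)C)C[C@@H](C)CO[Si](c2ccccc2)(c3ccccc3)C(C)(C)C
F8 | step 14 | vinyl lactone primary alcohol | C=C1C(=O)O[C@H](C=C)[C@H]1[C@H](OC(=O)CC(C)C)C[C@@H](C)CO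
F9 | step 14 | vinyl lactone aldehyde | C=C1C(=O)O[C@H](C=C)[C@H]1[C@H](OC(=O)CC(C)C)C[C@@H](C)C=O
F10 | step 14 | isopropenyl carbinol diene (carbinol epimers) | C=C1C(=O)O[C@H](C=C)[C@H]1[C@H](OC(=O)CC(C)C)C[C@@H](C)C(O)C(C)=C
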